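## Analysis of the target

CNP0233746.1 is a germacranolide, and germacrane numbering is used throughout. Ring A is the ten-membered carbocycle C1–C10. Ring B is the butenolide O–C12(=O)–C11=C7–C6, fused to ring A at C6–C7, so the tetrasubstituted C7=C11 olefin is exocyclic to ring A. C11 carries C13 (CH2OAc), C10 carries the exocyclic methylene C14, C4 carries the methyl C15, and the C8 oxygen is esterified with 2-(hydroxymethyl)acrylic acid.

The SMILES is read as (1R,2S,4R,5R,6S,8S). The C1–C2 oxirane is cis (it derives from a Z olefin) and the trisubstituted C4–C5 oxirane is trans (from an E olefin). The C5 and C6 oxygens are syn (threo), and the C6 and C8 oxygens are 1,3-syn across the planar C7, which offers no direct acyclic stereocontrol between them.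

Sensitive points:
- C6–H is γ to the lactone carbonyl and next to the oxirane carbon C5, so base can open the oxirane by E1cB.
- The vinyl oxirane C14=C10–C1(O)C2 is acid-labile.
- The acrylate and the butenolide are Michael acceptors, and C13 bears an allylic acetate.

The hard problems are the strained medium ring carrying four rigid units, a tetrasubstituted olefin with four different carbon substituents, and two acrylate-derived units that must end up differently functionalised.

The feature that invites the key move is the array C14=C10–C1–C2 in ring A. It is the mono-epoxide of a 2-substituted 1,3-diene, and that diene is the retron of an enyne metathesis between an alkyne C10≡C1 and an olefin at C2. One operation can therefore close ring A, create both olefins of the diene and bring in C14.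

## Retrosynthetic reasoning

**24 ⇒ 23 (C1–O and C2–O).** The oxirane oxygen on C1–C2 is removed last. The vinyl oxirane is the most acid-labile group, so no deprotection should follow it. The forward step must oxidise the cis C1=C2 olefin of 23 and leave C10=C14 alone, on the face that gives 1R,2S.

**23 ⇒ 19 (ester bonds at O8 and O13).** The side-chain ester and the acetate are peeled back to the bis-silyl ether 19 through 22, 21 and 20. No skeletal bond is cut; the acid 14 serves as the acyl donor.

**19 ⇒ 17 (C1=C2 and C10=C14, key step).** Both olefins of the diene are cut. What remains is the monocyclic butenolide 17 with a terminal alkyne (C10≡C1) on the C8 arm and an allyl group (C2) on the oxirane arm; C14 comes from the metathesis co-reagent. The cut is made here because the diene then need not be built in the open chain and no stereocentre is put at risk in the ring closure. All four stereocentres of 19 are already present in 17. The forward reaction has to close a ten-membered ring and deliver the Z olefin.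

**17 ⇒ 15 (C7=C11).** After removal of the alkyne cap (17 ⇐ 16), the butenolide olefin is cut by ring-closing metathesis, leading to the ester 15 of the C6 carbinol with acid 14 and a methylene group on C7. Ring formation fixes the olefin geometry, so the four different substituents need no E/Z control, and the lactone forms under neutral conditions.

**15 ⇒ 11 + 14 (C6–O).** The ester is made with inversion at C6. This turns the 5,6-anti carbinol 11, which is the expected product of the fragment union, into the 5,6-syn ester that the target needs.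

**11 ⇒ 9 + 4 (C6–C7).** The carbinol carbon C6 is joined to the vinyl carbon C7 by addition of the vinyllithium 10 (from bromide 9) to the epoxy aldehyde 4.

**4 ⇒ 3 ⇒ 2 ⇒ 1.** The aldehyde comes from epoxy alcohol 3. Its C4 and C5 centres are set by reagent-controlled epoxidation of the E allylic alcohol 2, and the E geometry is set by syn carbometalation of enyne 1.

**9 ⇒ 8 ⇒ 6 + 7, and 6 ⇒ 5 (C8–C9).** C8 is set by enantioselective propargylation of the α-bromo enal 6 with boronate 7. The enal supplies C7 as a vinyl bromide and C8 as the carbonyl carbon.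

**14 ⇒ 13 ⇒ 12.** The acid used twice (C11–C13 of ring B and the C8 side chain) comes from the commercial hydroxy ester 12.

## Alternatives that were turned down

**Alternative 1:** the textbook route cuts C8–C9. An intramolecular Nozaki–Hiyama–Kishi allylation of bromo aldehyde A1 would close ring A and give alcohol 21. It was turned down for these reasons:
- A1 must already contain the butenolide, the C4–C5 oxirane and the Z diene. The diene would need its own cross-coupling and semi-reduction steps in the open chain, whereas the chosen key step makes it while closing the ring.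
- The formyl group on C7 is a vinylogous glyoxylate, prone to hydration and to attack at C7, and its alcohol precursor would have to be told apart from C13–OH.
- The ring closure forms one bond only and creates C8 without control, because C6 sits across the planar C7.

**Alternative 2:** cut C6–C7 and O–C12 together. A chromium/nickel-mediated vinyl–aldehyde coupling of iodo enoate aldehyde A2 with spontaneous lactonisation would close both rings in one step and give A3. This is the most attractive rival, but it was turned down for these reasons: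
- The polar Felkin–Anh mode puts the nucleophile anti to the oxirane C5–O bond and predicts the 5,6-anti product, the wrong C6 epimer.
- Once the lactone has formed there is no free hydroxyl for an inversion, and base epimerisation at C6 would open the oxirane by E1cB.
- The tetrasubstituted Z β-iodo enoate needs Lewis-acidic iodide addition/aldol chemistry that an oxirane would not survive, and its C–I bond would not survive the palladium and semi-reduction steps required for the Z diene. The ordering and protecting-group steps make the route longer than the chosen one.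

**Alternative 3:** cut C2–C3 and re-form C5–C10. An anionic oxy-Cope ring expansion of the trans-divinylcyclohexanol A4 to cyclodecenone A5 would set the E C4=C5 olefin and leave a C10 carbonyl for methylenation. It was turned down for these reasons:
- The C8 silyloxy group is β to the C10 carbonyl in A5, so the strongly basic alkoxide/enolate conditions invite E1cB loss of that oxygen.
- A4 needs four stereocentres on a cyclohexane, two of which are destroyed.
- The butenolide, the C1=C2 unsaturation, both oxiranes and C14 would all still have to be added on a medium ring prone to transannular reactions, so the step count is far higher.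

Key step: step 13

Remark: 2-bromoprop-2-enal is prepared fresh from acrolein (step 4) rather than assumed to be in stock.

## Steps

Step 1
Reactants: 1 pent-1-en-4-yne
Product: 2 (2E)-3-methylhexa-2,5-dien-1-ol
Conditions: Me3Al, Cp2ZrCl2 (cat.), CH2Cl2, 0 °C to rt; then n-BuLi, (CH2O)n, THF, −30 °C to rt
Reagents that add atoms: trimethylaluminium, C[Al](C)C; paraformaldehyde (as formaldehyde), C=O
Why: Negishi zirconium-catalysed carboalumination adds methyl and aluminium syn across the alkyne with methyl on the internal carbon, and the alkenyl aluminate is hydroxymethylated with retention, so the E allylic alcohol should result; the isolated terminal olefin does not react.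

Step 2
Reactants: 2 (2E)-3-methylhexa-2,5-dien-1-ol
Product: 3 [(2R,3R)-3-methyl-3-(prop-2-en-1-yl)oxiran-2-yl]methanol
Conditions: Ti(OiPr)4 (cat.), D-(−)-diethyl tartrate (cat.), t-BuOOH, 4 Å molecular sieves, CH2Cl2, −20 °C
Reagents that add atoms: tert-butyl hydroperoxide, CC(C)(C)OO
Why: Sharpless asymmetric epoxidation of an E 3-methyl allylic alcohol; the D-(−)-tartrate should deliver oxygen to the face that gives the 2R,3R oxirane (C5 and C4 of the target), and only the allylic olefin is activated by the titanium alkoxide.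

Step 3
Reactants: 3 [(2R,3R)-3-methyl-3-(prop-2-en-1-yl)oxiran-2-yl]methanol
Product: 4 (2S,3R)-3-methyl-3-(prop-2-en-1-yl)oxirane-2-carbaldehyde
Conditions: Dess–Martin periodinane, NaHCO3, CH2Cl2, 0 °C
Reagents that add atoms: none
Why: Buffered Dess–Martin oxidation is neutral and should give the epoxy aldehyde without epimerisation or oxirane opening; the descriptor at C2 changes only because the formyl group outranks the ring carbon.

Step 4
Reactants: 5 prop-2-enal (acrolein)
Product: 6 2-bromoprop-2-enal
Conditions: Br2, CH2Cl2, −78 °C; then Et3N, 0 °C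
Reagents that add atoms: bromine, BrBr
Why: Bromine addition followed by E1cB loss of HBr from the α,β-dibromo aldehyde is the standard route to the α-bromo enal, which is used at once.

Step 5
Reactants: 6 2-bromoprop-2-enal; 7 trimethyl[3-(4,4,5,5-tetramethyl-1,3,2-dioxaborolan-2-yl)prop-1-yn-1-yl]silane
Product: 8 (3S)-2-bromo-6-(trimethylsilyl)hex-1-en-5-yn-3-ol
Conditions: Cu(O2CiPr)2 (cat.), MeO-BIBOP-type P-chiral bisphosphine (cat., enantiomer directing Si-face attack), LiOtBu (cat.), THF, −60 °C; aqueous work-up
Reagents that add atoms: none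
Why: Copper-catalysed asymmetric propargylation: boron-to-copper exchange gives an allenylcopper that adds to the aldehyde in the SE2′ sense, so the homopropargylic alcohol with the silyl-capped alkyne should form; the chiral ligand sets C8 (S requires Si-face attack) and enals are known to react 1,2.

Step 6
Reactants: 8 (3S)-2-bromo-6-(trimethylsilyl)hex-1-en-5-yn-3-ol
Product: 9 {[(3S)-2-bromo-6-(trimethylsilyl)hex-1-en-5-yn-3-yl]oxy}(tert-butyl)dimethylsilane
Conditions: TBSCl, imidazole, DMF, rt
Reagents that add atoms: tert-butyldimethylsilyl chloride, CC(C)(C)[Si](C)(C)Cl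
Why: Routine silylation; the silyl ether withstands organolithium, Mitsunobu and metathesis conditions and leaves C8 untouched.

Step 7
Reactants: 9 {[(3S)-2-bromo-6-(trimethylsilyl)hex-1-en-5-yn-3-yl]oxy}(tert-butyl)dimethylsilane; 4 (2S,3R)-3-methyl-3-(prop-2-en-1-yl)oxirane-2-carbaldehyde
Product: 11 (1R,3S)-3-{[tert-butyl(dimethyl)silyl]oxy}-2-methylidene-1-[(2R,3R)-3-methyl-3-(prop-2-en-1-yl)oxiran-2-yl]-6-(trimethylsilyl)hex-5-yn-1-ol, via vinyllithium 10 (not isolated)
Conditions: t-BuLi (2 equiv), Et2O, −78 °C; then 4, −78 °C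
Reagents that add atoms: none
Why: Bromine–lithium exchange on the 2-bromoalkene is faster than any deprotonation at −78 °C and the vinyllithium adds to the aldehyde; polar Felkin–Anh attack anti to the oxirane C–O bond should favour the 5,6-anti (6R) carbinol, and its C6 epimer would not be lost (see the fallback to step 10).

Step 8
Reactants: 12 methyl 2-(hydroxymethyl)prop-2-enoate
Product: 13 methyl 2-({[tert-butyl(dimethyl)silyl]oxy}methyl)prop-2-enoate
Conditions: TBSCl, imidazole, CH2Cl2, 0 °C
Reagents that add atoms: tert-butyldimethylsilyl chloride, CC(C)(C)[Si](C)(C)Cl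
Why: Routine silylation of the primary allylic alcohol.

Step 9
Reactants: 13 methyl 2-({[tert-butyl(dimethyl)silyl]oxy}methyl)prop-2-enoate
Product: 14 2-({[tert-butyl(dimethyl)silyl]oxy}methyl)prop-2-enoic acid
Conditions: LiOH, THF/H2O, 0 °C; then 1 M HCl to pH 4
Reagents that add atoms: lithium hydroxide, [Li+].[OH-]
Why: Saponification of the methyl ester under cold conditions that a primary silyl ether tolerates.

Step 10
Reactants: 11 (1R,3S)-3-{[tert-butyl(dimethyl)silyl]oxy}-2-methylidene-1-[(2R,3R)-3-methyl-3-(prop-2-en-1-yl)oxiran-2-yl]-6-(trimethylsilyl)hex-5-yn-1-ol; 14 2-({[tert-butyl(dimethyl)silyl]oxy}methyl)prop-2-enoic acid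
Product: 15 (1S,3S)-3-{[tert-butyl(dimethyl)silyl]oxy}-2-methylidene-1-[(2R,3R)-3-methyl-3-(prop-2-en-1-yl)oxiran-2-yl]-6-(trimethylsilyl)hex-5-yn-1-yl 2-({[tert-butyl(dimethyl)silyl]oxy}methyl)prop-2-enoate
Conditions: PPh3, DIAD, toluene, 0 °C to rt
Reagents that add atoms: none
Why: Mitsunobu esterification proceeds by SN2 inversion, a known way to invert α-epoxy carbinols, and should convert the 5,6-anti alcohol into the 5,6-syn (6S) ester of the target; the silyl-protected acid is used because an allylic acetate in the acid would be open to SN2′ attack by the phosphine.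

Step 11
Reactants: 15 (1S,3S)-3-{[tert-butyl(dimethyl)silyl]oxy}-2-methylidene-1-[(2R,3R)-3-methyl-3-(prop-2-en-1-yl)oxiran-2-yl]-6-(trimethylsilyl)hex-5-yn-1-yl 2-({[tert-butyl(dimethyl)silyl]oxy}methyl)prop-2-enoate
Product: 16 (5S)-3-({[tert-butyl(dimethyl)silyl]oxy}methyl)-4-[(1S)-1-{[tert-butyl(dimethyl)silyl]oxy}-4-(trimethylsilyl)but-3-yn-1-yl]-5-[(2R,3R)-3-methyl-3-(prop-2-en-1-yl)oxiran-2-yl]furan-2(5H)-one
Conditions: RuCl2(=CH–C6H4–2-OiPr)[1,3-bis(2-methylphenyl)imidazolidin-2-ylidene] (10 mol %), toluene (2 mM), 80 °C, argon sparge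
Reagents that add atoms: none
Why: Ring-closing metathesis of the two 1,1-disubstituted olefins gives the tetrasubstituted butenolide, a transformation known for methallyl methacrylate-type dienes with ruthenium catalysts carrying a less hindered carbene ligand; the allyl group cannot close a six-membered ring onto C7 because C3 and C6 are trans on the oxirane, the silyl cap keeps the alkyne out of enyne metathesis, and any homodimer at the allyl terminus is returned to monomer by ethylene in step 13.

Step 12
Reactants: 16 (5S)-3-({[tert-butyl(dimethyl)silyl]oxy}methyl)-4-[(1S)-1-{[tert-butyl(dimethyl)silyl]oxy}-4-(trimethylsilyl)but-3-yn-1-yl]-5-[(2R,3R)-3-methyl-3-(prop-2-en-1-yl)oxiran-2-yl]furan-2(5H)-one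
Product: 17 (5S)-4-[(1S)-1-{[tert-butyl(dimethyl)silyl]oxy}but-3-yn-1-yl]-3-({[tert-butyl(dimethyl)silyl]oxy}methyl)-5-[(2R,3R)-3-methyl-3-(prop-2-en-1-yl)oxiran-2-yl]furan-2(5H)-one
Conditions: AgNO3 (cat.), acetone/H2O, rt
Reagents that add atoms: none
Why: Silver-catalysed protiodesilylation removes only the alkynyl silyl group under neutral conditions, so the base-sensitive C6–H/oxirane pair and both silyl ethers should survive.

Step 13
Reactants: 17 (5S)-4-[(1S)-1-{[tert-butyl(dimethyl)silyl]oxy}but-3-yn-1-yl]-3-({[tert-butyl(dimethyl)silyl]oxy}methyl)-5-[(2R,3R)-3-methyl-3-(prop-2-en-1-yl)oxiran-2-yl]furan-2(5H)-one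
Product: 19 (1Z,4R,5R,6S,8S)-8,13-bis{[tert-butyl(dimethyl)silyl]oxy}-4,5-epoxygermacra-1,7(11),10(14)-trien-6,12-olide, via butadiene 18 (not isolated)
Conditions: ethylene (1 atm), second-generation Grubbs catalyst RuCl2(=CHPh)(PCy3)(H2IMes) (10 mol %), CH2Cl2, 40 °C; then argon sparge, dilution to 1 mM in toluene, second-generation Hoveyda–Grubbs catalyst RuCl2(=CH–C6H4–2-OiPr)(H2IMes) (10 mol %), 80 °C
Reagents that add atoms: ethylene, C=C
Why: This is a ring-closing enyne metathesis in its ethylene-relayed form: a ruthenium methylidene adds to the terminal alkyne C10≡C1 and the resulting vinyl carbene is released by ethylene as the 2-substituted butadiene 18, so that C14 enters from ethylene and C1 becomes a vinyl terminus. After ethylene is purged and the solution diluted, the alkylidene formed at the allyl terminus C2 closes onto that vinyl group and expels ethylene, which makes ring A through the C1=C2 bond; the closest known reaction type is ethylene-mediated enyne cross-metathesis followed by diene–ene ring-closing metathesis, as used for macrocyclic 1,3-dienes with an exocyclic methylene. The ring closed is the ten-membered carbocycle, formally by the endo mode of enyne ring closure, with both former alkyne carbons ending in or on the ring. No stereocentre is formed; the element to control is the C1=C2 geometry, and Z is expected because ring A already holds the trans C4–C5 oxirane and the planar butenolide, and two trans units separated only by C3 cannot be spanned comfortably by the remaining ring atoms, while the reversible metathesis lets the less strained olefin accumulate. Site selectivity rests on the substrate: the butenolide olefin is tetrasubstituted and electron-poor and C10=C14 is 1,1-disubstituted, so only the two monosubstituted termini react and a nine-membered closure onto C10 is disfavoured. Ring closure against oligomerisation is secured by dilution and by the pre-organisation from the trans oxirane and the lactone, and acyclic dimers formed through the allyl terminus are cleaved again under ethylene.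

Step 14
Reactants: 19 (1Z,4R,5R,6S,8S)-8,13-bis{[tert-butyl(dimethyl)silyl]oxy}-4,5-epoxygermacra-1,7(11),10(14)-trien-6,12-olide
Product: 20 (1Z,4R,5R,6S,8S)-4,5-epoxy-8,13-dihydroxygermacra-1,7(11),10(14)-trien-6,12-olide
Conditions: HF·pyridine, pyridine, THF, 0 °C to rt
Reagents that add atoms: none
Why: Pyridine-buffered HF·pyridine removes both silyl ethers without base, which spares the C6–H/oxirane pair; the acid-labile vinyl oxirane is not yet present.

Step 15
Reactants: 20 (1Z,4R,5R,6S,8S)-4,5-epoxy-8,13-dihydroxygermacra-1,7(11),10(14)-trien-6,12-olide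
Product: 21 (1Z,4R,5R,6S,8S)-13-acetoxy-4,5-epoxy-8-hydroxygermacra-1,7(11),10(14)-trien-6,12-olide
Conditions: AcCl, 2,4,6-collidine, CH2Cl2, −78 °C
Reagents that add atoms: acetyl chloride, CC(=O)Cl
Why: Acetyl chloride with a hindered pyridine at low temperature acylates primary alcohols selectively, so the primary allylic C13 hydroxyl should react and the hindered secondary C8 hydroxyl should not.

Step 16
Reactants: 21 (1Z,4R,5R,6S,8S)-13-acetoxy-4,5-epoxy-8-hydroxygermacra-1,7(11),10(14)-trien-6,12-olide; 14 2-({[tert-butyl(dimethyl)silyl]oxy}methyl)prop-2-enoic acid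
Product: 22 (1Z,4R,5R,6S,8S)-13-acetoxy-4,5-epoxy-8-{[2-({[tert-butyl(dimethyl)silyl]oxy}methyl)prop-2-enoyl]oxy}germacra-1,7(11),10(14)-trien-6,12-olide
Conditions: DCC, DMAP (cat.), CH2Cl2, 0 °C
Reagents that add atoms: none
Why: Steglich esterification acylates the C8 hydroxyl with retention; low temperature and catalytic DMAP keep acetyl migration and deprotonation at C6 in check.

Step 17
Reactants: 22 (1Z,4R,5R,6S,8S)-13-acetoxy-4,5-epoxy-8-{[2-({[tert-butyl(dimethyl)silyl]oxy}methyl)prop-2-enoyl]oxy}germacra-1,7(11),10(14)-trien-6,12-olide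
Product: 23 (1Z,4R,5R,6S,8S)-13-acetoxy-4,5-epoxy-8-{[2-(hydroxymethyl)prop-2-enoyl]oxy}germacra-1,7(11),10(14)-trien-6,12-olide
Conditions: HF·pyridine, pyridine, THF, 0 °C
Reagents that add atoms: none
Why: A primary silyl ether is cleaved quickly by buffered HF·pyridine, and both esters and the trisubstituted oxirane are expected to tolerate these conditions.

Step 18
Reactants: 23 (1Z,4R,5R,6S,8S)-13-acetoxy-4,5-epoxy-8-{[2-(hydroxymethyl)prop-2-enoyl]oxy}germacra-1,7(11),10(14)-trien-6,12-olide
Product: 24 (1R,2S,4R,5R,6S,8S)-13-acetoxy-1,2:4,5-diepoxy-8-{[2-(hydroxymethyl)prop-2-enoyl]oxy}germacra-7(11),10(14)-dien-6,12-olide (CNP0233746.1)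
Conditions: D-glucose-derived N-(4-methylphenyl)oxazolidinone spiro ketone (0.3 equiv), Oxone, K2CO3/AcOH buffer (pH 8), Bu4NHSO4, DME/H2O, 0 °C
Reagents that add atoms: potassium peroxymonosulfate (Oxone), [K+].[O-]S(=O)(=O)OO
Why: Shi epoxidation with the oxazolidinone ketone class is selective for cis-disubstituted olefins that carry a conjugating substituent, which is the known basis for making vinyl cis-epoxides from conjugated dienes; the electron-poor acrylate and butenolide olefins are inert to the dioxirane. Oxygen transfer is concerted, so the cis geometry is kept, and by analogy with cis-β-methylstyrene (which gives the 1R,2S oxide) the D-glucose-derived ketone should give the 1R,2S oxirane.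

## Compound list

1 | pent-1-en-4-yne | C=CCC#C | starting material
2 | (2E)-3-methylhexa-2,5-dien-1-ol | OC/C=C(\C)CC=C | intermediate
3 | [(2R,3R)-3-methyl-3-(prop-2-en-1-yl)oxiran-2-yl]methanol | C=CC[C@@]1(C)O[C@@H]1CO | intermediate
4 | (2S,3R)-3-methyl-3-(prop-2-en-1-yl)oxirane-2-carbaldehyde | C=CC[C@@]1(C)O[C@@H]1C=O | intermediate
5 | prop-2-enal (acrolein) | C=CC=O | starting material
6 | 2-bromoprop-2-enal | C=C(Br)C=O | intermediate
7 | trimethyl[3-(4,4,5,5-tetramethyl-1,3,2-dioxaborolan-2-yl)prop-1-yn-1-yl]silane | C[Si](C)(C)C#CCB1OC(C)(C)C(C)(C)O1 | starting material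
8 | (3S)-2-bromo-6-(trimethylsilyl)hex-1-en-5-yn-3-ol | C=C(Br)[C@@H](O)CC#C[Si](C)(C)C | intermediate
9 | {[(3S)-2-bromo-6-(trimethylsilyl)hex-1-en-5-yn-3-yl]oxy}(tert-butyl)dimethylsilane | C=C(Br)[C@@H](O[Si](C)(C)C(C)(C)C)CC#C[Si](C)(C)C | intermediate
10 | [(3S)-3-{[tert-butyl(dimethyl)silyl]oxy}-6-(trimethylsilyl)hex-1-en-5-yn-2-yl]lithium | [Li]C(=C)[C@@H](O[Si](C)(C)C(C)(C)C)CC#C[Si](C)(C)C | intermediate
11 | (1R,3S)-3-{[tert-butyl(dimethyl)silyl]oxy}-2-methylidene-1-[(2R,3R)-3-methyl-3-(prop-2-en-1-yl)oxiran-2-yl]-6-(trimethylsilyl)hex-5-yn-1-ol | C=CC[C@@]1(C)O[C@@H]1[C@H](O)C(=C)[C@@H](O[Si](C)(C)C(C)(C)C)CC#C[Si](C)(C)C | intermediate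
12 | methyl 2-(hydroxymethyl)prop-2-enoate | C=C(CO)C(=O)OC | starting material
13 | methyl 2-({[tert-butyl(dimethyl)silyl]oxy}methyl)prop-2-enoate | C=C(CO[Si](C)(C)C(C)(C)C)C(=O)OC | intermediate
14 | 2-({[tert-butyl(dimethyl)silyl]oxy}methyl)prop-2-enoic acid | C=C(CO[Si](C)(C)C(C)(C)C)C(=O)O | intermediate
15 | (1S,3S)-3-{[tert-butyl(dimethyl)silyl]oxy}-2-methylidene-1-[(2R,3R)-3-methyl-3-(prop-2-en-1-yl)oxiran-2-yl]-6-(trimethylsilyl)hex-5-yn-1-yl 2-({[tert-butyl(dimethyl)silyl]oxy}methyl)prop-2-enoate | C=CC[C@@]1(C)O[C@@H]1[C@@H](OC(=O)C(=C)CO[Si](C)(C)C(C)(C)C)C(=C)[C@@H](O[Si](C)(C)C(C)(C)C)CC#C[Si](C)(C)C | intermediate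
16 | (5S)-3-({[tert-butyl(dimethyl)silyl]oxy}methyl)-4-[(1S)-1-{[tert-butyl(dimethyl)silyl]oxy}-4-(trimethylsilyl)but-3-yn-1-yl]-5-[(2R,3R)-3-methyl-3-(prop-2-en-1-yl)oxiran-2-yl]furan-2(5H)-one | C=CC[C@@]1(C)O[C@@H]1[C@H]1OC(=O)C(CO[Si](C)(C)C(C)(C)C)=C1[C@@H](O[Si](C)(C)C(C)(C)C)CC#C[Si](C)(C)C | intermediate
17 | (5S)-4-[(1S)-1-{[tert-butyl(dimethyl)silyl]oxy}but-3-yn-1-yl]-3-({[tert-butyl(dimethyl)silyl]oxy}methyl)-5-[(2R,3R)-3-methyl-3-(prop-2-en-1-yl)oxiran-2-yl]furan-2(5H)-one | C=CC[C@@]1(C)O[C@@H]1[C@H]1OC(=O)C(CO[Si](C)(C)C(C)(C)C)=C1[C@@H](O[Si](C)(C)C(C)(C)C)CC#C | intermediate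
18 | (5S)-4-[(1S)-1-{[tert-butyl(dimethyl)silyl]oxy}-3-methylidenepent-4-en-1-yl]-3-({[tert-butyl(dimethyl)silyl]oxy}methyl)-5-[(2R,3R)-3-methyl-3-(prop-2-en-1-yl)oxiran-2-yl]furan-2(5H)-one | C=CC[C@@]1(C)O[C@@H]1[C@H]1OC(=O)C(CO[Si](C)(C)C(C)(C)C)=C1[C@@H](O[Si](C)(C)C(C)(C)C)CC(=C)C=C | intermediate
19 | (1Z,4R,5R,6S,8S)-8,13-bis{[tert-butyl(dimethyl)silyl]oxy}-4,5-epoxygermacra-1,7(11),10(14)-trien-6,12-olide | CC(C)(C)[Si](C)(C)O[C@H]1CC(=C)/C=C\C[C@@]2(C)O[C@@H]2[C@H]2OC(=O)C(CO[Si](C)(C)C(C)(C)C)=C12 | intermediate
20 | (1Z,4R,5R,6S,8S)-4,5-epoxy-8,13-dihydroxygermacra-1,7(11),10(14)-trien-6,12-olide | O[C@H]1CC(=C)/C=C\C[C@@]2(C)O[C@@H]2[C@H]2OC(=O)C(CO)=C12 | intermediate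
21 | (1Z,4R,5R,6S,8S)-13-acetoxy-4,5-epoxy-8-hydroxygermacra-1,7(11),10(14)-trien-6,12-olide | O[C@H]1CC(=C)/C=C\C[C@@]2(C)O[C@@H]2[C@H]2OC(=O)C(COC(C)=O)=C12 | intermediate
22 | (1Z,4R,5R,6S,8S)-13-acetoxy-4,5-epoxy-8-{[2-({[tert-butyl(dimethyl)silyl]oxy}methyl)prop-2-enoyl]oxy}germacra-1,7(11),10(14)-trien-6,12-olide | CC(C)(C)[Si](C)(C)OCC(=C)C(=O)O[C@H]1CC(=C)/C=C\C[C@@]2(C)O[C@@H]2[C@H]2OC(=O)C(COC(C)=O)=C12 | intermediate
23 | (1Z,4R,5R,6S,8S)-13-acetoxy-4,5-epoxy-8-{[2-(hydroxymethyl)prop-2-enoyl]oxy}germacra-1,7(11),10(14)-trien-6,12-olide | C=C(CO)C(=O)O[C@H]1CC(=C)/C=C\C[C@@]2(C)O[C@@H]2[C@H]2OC(=O)C(COC(C)=O)=C12 | intermediate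
24 | (1R,2S,4R,5R,6S,8S)-13-acetoxy-1,2:4,5-diepoxy-8-{[2-(hydroxymethyl)prop-2-enoyl]oxy}germacra-7(11),10(14)-dien-6,12-olide (CNP0233746.1) | C=C(CO)C(=O)O[C@H]1CC(=C)[C@H]2O[C@H]2C[C@@]2(C)O[C@@H]2[C@H]2OC(=O)C(COC(C)=O)=C12 | target

## Step count and least certain steps

Total step count: 18. Longest linear sequence: 13 steps (steps 1, 2, 3, 7 and 10 to 18).

**Step 13 (key step).** The most likely failures are intermolecular metathesis (cyclic dimers and oligomers) and ring closure to the 1E olefin, because a ten-membered ring with three rigid units is strained and the olefin geometry is set by ring strain alone. Dimers can be re-submitted under ethylene, but the geometry cannot be steered by dilution. Fallback: set out from 17 and carry out the ring closure as described. If the geometric isomer (1E,4R,5R,6S,8S)-8,13-bis{[tert-butyl(dimethyl)silyl]oxy}-4,5-epoxygermacra-1,7(11),10(14)-trien-6,12-olide F1 is obtained, correct the geometry after the ring is made by triplet-sensitised E-to-Z isomerisation of the conjugated diene (benzophenone or an iridium photosensitiser, visible or near-UV light, degassed MeCN). This should enrich the twisted Z diene, which has the higher triplet energy, and the route is rejoined at 19.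

**Step 11.** Ring closure between two hindered 1,1-disubstituted olefins may be too slow, so that catalyst decomposition and cross-metathesis at the free allyl terminus win. Fallback: build the butenolide by a chromium/nickel coupling instead, setting out from 9 and 4.
- Double dehydrobromination/metalation of 9 (LDA, THF, −78 °C) and trapping with methyl chloroformate gives methyl (4S)-4-{[tert-butyl(dimethyl)silyl]oxy}-7-(trimethylsilyl)hepta-2,6-diynoate F2.
- Conjugate addition of iodide with aldol capture by formaldehyde (MgI2, CH2O, CH2Cl2, 0 °C) gives methyl (2Z,4S)-4-{[tert-butyl(dimethyl)silyl]oxy}-2-(hydroxymethyl)-3-iodo-7-(trimethylsilyl)hept-2-en-6-ynoate F3.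
- Silylation (TBSCl, imidazole) gives methyl (2Z,4S)-4-{[tert-butyl(dimethyl)silyl]oxy}-2-({[tert-butyl(dimethyl)silyl]oxy}methyl)-3-iodo-7-(trimethylsilyl)hept-2-en-6-ynoate F4.
- Nozaki–Hiyama–Kishi coupling of F4 with 4 (CrCl2, NiCl2 cat., a chiral sulfonamide ligand on chromium to override the Felkin preference) is followed by spontaneous lactonisation of the γ-hydroxy Z enoate, and the route is rejoined at 16.

**Step 18.** Oxygen transfer may go to the exocyclic C10=C14 olefin or to the wrong face of C1=C2, because both olefins of the diene are disubstituted and conjugated. Fallback: move the oxidation forward to alcohol 21 and change the oxygen-transfer manifold to a stepwise metal-oxo transfer, which selects cis-1,2-disubstituted conjugated olefins by side-on approach rather than by nucleophilicity.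
- Jacobsen epoxidation of 21 with (R,R)-[N,N′-bis(3,5-di-tert-butylsalicylidene)cyclohexane-1,2-diaminato]MnCl, mCPBA and N-methylmorpholine N-oxide in CH2Cl2 at −78 °C should give (1R,2S,4R,5R,6S,8S)-13-acetoxy-1,2:4,5-diepoxy-8-hydroxygermacra-7(11),10(14)-dien-6,12-olide F5.
- Steglich esterification with 14 gives (1R,2S,4R,5R,6S,8S)-13-acetoxy-1,2:4,5-diepoxy-8-{[2-({[tert-butyl(dimethyl)silyl]oxy}methyl)prop-2-enoyl]oxy}germacra-7(11),10(14)-dien-6,12-olide F6.
- Desilylation with acetic acid-buffered TBAF (THF, 0 °C) rejoins the route at 24.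

**Step 10.** The hindered allylic, oxirane-flanked carbinol may undergo SN2′ attack at the methylidene terminus or elimination instead of clean inversion. Fallback: avoid the inversion altogether, setting out from 9 and 4. Transmetalate the vinyllithium 10 with MgBr2·OEt2 and add it to 4 in CH2Cl2 under chelation control (aldehyde and oxirane oxygens on magnesium). This should give the 5,6-syn alcohol (1S,3S)-3-{[tert-butyl(dimethyl)silyl]oxy}-2-methylidene-1-[(2R,3R)-3-methyl-3-(prop-2-en-1-yl)oxiran-2-yl]-6-(trimethylsilyl)hex-5-yn-1-ol F7. Acylation of F7 with 14 under Steglich conditions (DCC, DMAP), with retention, rejoins the route at 15. The same acylation also converges any F7 formed as the minor product of step 7.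

**Step 5.** The α-bromo enal may give low enantioselectivity, allenyl carbinol or conjugate addition. Fallback: set out from 6. Zinc-mediated Barbier propargylation with 3-bromo-1-(trimethylsilyl)prop-1-yne gives rac-2-bromo-6-(trimethylsilyl)hex-1-en-5-yn-3-ol F8. Lipase-catalysed kinetic resolution with vinyl acetate then converts the unwanted enantiomer into (3R)-2-bromo-6-(trimethylsilyl)hex-1-en-5-yn-3-yl acetate F9 and leaves the S alcohol, which rejoins the route at 8.

## Further compounds

F1 | step 13 | (1E,4R,5R,6S,8S)-8,13-bis{[tert-butyl(dimethyl)silyl]oxy}-4,5-epoxygermacra-1,7(11),10(14)-trien-6,12-olide | CC(C)(C)[Si](C)(C)O[C@H]1CC(=C)/C=C/C[C@@]2(C)O[C@@H]2[C@H]2OC(=O)C(CO[Si](C)(C)C(C)(C)C)=C12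
F2 | step 11 | methyl (4S)-4-{[tert-butyl(dimethyl)silyl]oxy}-7-(trimethylsilyl)hepta-2,6-diynoate | COC(=O)C#C[C@@H](O[Si](C)(C)C(C)(C)C)CC#C[Si](C)(C)C
F3 | step 11 | methyl (2Z,4S)-4-{[tert-butyl(dimethyl)silyl]oxy}-2-(hydroxymethyl)-3-iodo-7-(trimethylsilyl)hept-2-en-6-ynoate | COC(=O)/C(CO)=C(\I)[C@@H](O[Si](C)(C)C(C)(C)C)CC#C[Si](C)(C)C
F4 | step 11 | methyl (2Z,4S)-4-{[tert-butyl(dimethyl)silyl]oxy}-2-({[tert-butyl(dimethyl)silyl]oxy}methyl)-3-iodo-7-(trimethylsilyl)hept-2-en-6-ynoate | COC(=O)/C(CO[Si](C)(C)C(C)(C)C)=C(\I)[C@@H](O[Si](C)(C)C(C)(C)C)CC#C[Si](C)(C)C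
F5 | step 18 | (1R,2S,4R,5R,6S,8S)-13-acetoxy-1,2:4,5-diepoxy-8-hydroxygermacra-7(11),10(14)-dien-6,12-olide | O[C@H]1CC(=C)[C@H]2O[C@H]2C[C@@]2(C)O[C@@H]2[C@H]2OC(=O)C(COC(C)=O)=C12
F6 | step 18 | (1R,2S,4R,5R,6S,8S)-13-acetoxy-1,2:4,5-diepoxy-8-{[2-({[tert-butyl(dimethyl)silyl]oxy}methyl)prop-2-enoyl]oxy}germacra-7(11),10(14)-dien-6,12-olide | CC(C)(C)[Si](C)(C)OCC(=C)C(=O)O[C@H]1CC(=C)[C@H]2O[C@H]2C[C@@]2(C)O[C@@H]2[C@H]2OC(=O)C(COC(C)=O)=C12
F7 | step 10 | (1S,3S)-3-{[tert-butyl(dimethyl)silyl]oxy}-2-methylidene-1-[(2R,3R)-3-methyl-3-(prop-2-en-1-yl)oxiran-2-yl]-6-(trimethylsilyl)hex-5-yn-1-ol | C=CC[C@@]1(C)O[C@@H]1[C@@H](O)C(=C)[C@@H](O[Si](C)(C)C(C)(C)C)CC#C[Si](C)(C)C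
F8 | step 5 | rac-2-bromo-6-(trimethylsilyl)hex-1-en-5-yn-3-ol | C=C(Br)C(O)CC#C[Si](C)(C)C
F9 | step 5 | (3R)-2-bromo-6-(trimethylsilyl)hex-1-en-5-yn-3-yl acetate | C=C(Br)[C@H](OC(C)=O)CC#C[Si](C)(C)C
A1 | alternative 1 | [(5S)-5-{(2R,3R)-3-[(2Z)-4-(bromomethyl)penta-2,4-dien-1-yl]-3-methyloxiran-2-yl}-4-formyl-2-oxo-2,5-dihydrofuran-3-yl]methyl acetate | BrCC(=C)/C=C\C[C@@]1(C)O[C@@H]1[C@H]1OC(=O)C(COC(C)=O)=C1C=O
A2 | alternative 2 | methyl (2Z,4S,7Z)-2-[(acetyloxy)methyl]-4-{[tert-butyl(dimethyl)silyl]oxy}-9-[(2R,3S)-3-formyl-2-methyloxiran-2-yl]-3-iodo-6-methylidenenona-2,7-dienoate | O=C[C@H]1O[C@]1(C)C/C=C\C(=C)C[C@H](O[Si](C)(C)C(C)(C)C)/C(I)=C(\COC(C)=O)C(=O)OC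
A3 | alternative 2 | (1Z,4R,5R,6S,8S)-13-acetoxy-8-{[tert-butyl(dimethyl)silyl]oxy}-4,5-epoxygermacra-1,7(11),10(14)-trien-6,12-olide | CC(C)(C)[Si](C)(C)O[C@H]1CC(=C)/C=C\C[C@@]2(C)O[C@@H]2[C@H]2OC(=O)C(COC(C)=O)=C12
A4 | alternative 3 | 6,10-bis{[tert-butyl(dimethyl)silyl]oxy}-8-ethenyl-7-(prop-1-en-2-yl)-1,4-dioxaspiro[4.5]decan-8-ol (ethenyl and propenyl groups trans; ring carbons 6, 7, 8, 9, 10 are germacrane C6, C5, C10, C9, C8) | C=C[C@@]1(O)C[C@H](O[Si](C)(C)C(C)(C)C)C2(OCCO2)[C@H](O[Si](C)(C)C(C)(C)C)[C@@H]1C(C)=C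
A5 | alternative 3 | (7E)-6,14-bis{[tert-butyl(dimethyl)silyl]oxy}-8-methyl-1,4-dioxaspiro[4.9]tetradec-7-en-12-one | O=C1CCC/C(C)=C/[C@@H](O[Si](C)(C)C(C)(C)C)C2(OCCO2)[C@@H](O[Si](C)(C)C(C)(C)C)C1
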